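The earlier runs and the new flask were generated by integration from invented constants; the scatter is artificial.

What I wanted from the west flask was how much target it holds at 8.0 d, and whether any option can still add more than 2 percentage points.

| flask | starting material | second substrate | free enzyme | temperature | remark | time |
|---|---|---|---|---|---|---|
| west | 20 mM | 18 mM | 1.7 µM | 30 °C | the very flask that is asked about, followed so far |  |
| south-east | 20 mM | 18 mM | 0.85 µM | 30 °C | run made earlier |  |
| flask | 20 mM | 18.0 mM | 1.7 µM | 30 °C |  | 8.0 d |

| run | time / h | target / % | starting material / % |
|---|---|---|---|
| west | 10.0 | 12.7 | 3.3 |
| west | 20.0 | 14.1 | 0.7 |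
| west | 50.0 | 14.3 | 0 |
| west | 120 | 14.4 | 0 |
| south-east | 1.50 | 2.5 | 89.6 |
| south-east | 4.00 | 1.8 | 68.8 |
| south-east | 8.00 | 3.7 | 37.4 |
| south-east | 12.0 | 5.6 | 15.9 |

(standard deviation of a reading: 1 percentage point)

- autumn: at 8.0 d take out 90% of the target then present, then wait 15 d
- dusk: change nothing and wait 15 d more
- midnight: at 8.0 d add free enzyme, 100% of the amount charged, then wait 15 d
- summer: at 8.0 d add second substrate, 100% of the amount charged, then wait 15 d
- winter: at 8.0 d raise the temperature by 10 K, then wait 15 d

* target, in percent of the starting material first charged, at 8.0 d
* which option adds most target ("none" when 2 percentage points or less is all one gets) (autumn / dusk / midnight / summer / winter / none)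
* target present, with what was taken out counted in, in percent of the starting material first charged, after autumn
* target present, with what was taken out counted in, in percent of the starting material first charged, after summer

- in percentages every species weighs as the starting material in it: one side product counts as two
- target taken out counts as made
- the earlier runs were read with a standard deviation of 1 percentage point
- what may be going on: free enzyme -> unfolded enzyme; starting material + free enzyme <-> first complex; first complex -> loaded enzyme + first product; second substrate + loaded enzyme <-> second complex; second complex -> free enzyme + target; starting material + target -> side product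
- the earlier runs do not show what temperature does; that part of a forecast is a guess
- additions bring no volume worth counting

I ran the flask slowly in my head. At the start, each round of the enzyme takes one starting material and one second substrate and lets out one first product and one target. The south-east run, with 0.85 µM of free enzyme, shows this stage: at 1.50 h starting material read 89.6% and target 2.5%.

In the middle of the south-east run, starting material still stood far above target (68.8% against 1.8% at 4.00 h); of the 31.2% of starting material that had gone by then, target read 1.8%, so I took the rest to have become side product. So I counted in pairs: one second substrate takes two starting materials out when the target it made is eaten, one in the round and one with that target. I took 1.80 as the reach, twice the second substrate charged over the starting material charged. With the enzyme working, no other path and every target eaten, a reach above one makes starting material the limiting reagent; below one, second substrate ends first and a share of one minus the reach of starting material stays.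

At the end of the west run, starting material read 0% at 50.0 h, and target stood flat, 14.3% there and 14.4% at 120 h. The starting material of the west run, read roughly between its first two readings, lost a factor of 10 every 14.8 h. At that pace the time up to 8.0 d holds about 11.6 such factors. I committed to the flat reading and to no useful option.

The forecast said the same: 14.4% at 8.0 d, best none, 14.4% after autumn and 14.4% after summer. Its ground was “With no starting material left, the side reaction has stopped too.”

The flask gave 15.2% at 8.0 d, best none, 15.2% after autumn and 15.2% after summer.

    free enzyme → unfolded enzyme (k = 0.00610 h⁻¹, Ea = 247 kJ mol⁻¹)
    starting material + free enzyme ⇌ first complex (K = 120 M⁻¹, k = 1.30 × 10⁷ M⁻¹ h⁻¹, Ea = 36.0 kJ mol⁻¹, ΔH = −15.0 kJ mol⁻¹)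
    first complex → loaded enzyme + first product (k = 2600 h⁻¹, Ea = 66.0 kJ mol⁻¹)
    second substrate + loaded enzyme ⇌ second complex (K = 160 M⁻¹, k = 2.70 × 10⁷ M⁻¹ h⁻¹, Ea = 33.0 kJ mol⁻¹, ΔH = −52.0 kJ mol⁻¹)
    second complex → free enzyme + target (k = 3800 h⁻¹, Ea = 81.0 kJ mol⁻¹)
    starting material + target → side product (k = 86.0 M⁻¹ h⁻¹, Ea = 53.0 kJ mol⁻¹)
    (constants at 30 °C)

At 3.34 h in the flask, target was made 1.17 times as fast as it was used up, each step taken net, and by the side path starting material had a half-life of 5.3 h. At 192 h the flask, with its reach of 1.80, held starting material 0%, target 15.2%, side product 84.8% and 36% of its second substrate. The neighbour charged with 80 mM of starting material has a reach of 0.450; it ended with second substrate 0%, target 0%, and starting material 55.0%, where one minus the reach gives 55.0%.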